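**Plan**

Locants: unprimed = chroman-4-one (rings A/C); primed = the 2,2-dimethyl-2H-chromene unit.

1. The first retrosynthetic cut is the C3–H bond: the only stereocentre is erased to the achiral C3=C4 enol allyl carbonate of the racemate, with 7-OH also as allyl carbonate.
2. Next the C3–C6' bond is cut (chromanone enolate + 6'-bromochromene), then the pyran ring of the chromene (C4a'–C4' and O1'–C2') back to an aryl 1,1-dimethylpropargyl ether.
3. Forward: the chromene pyran ring is closed first by a propargyl Claisen/oxa-6π cascade. Rings A/C are bought intact as 7-hydroxychroman-4-one and joined by Pd α-arylation without stereocontrol.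
4. After MOM removal and double O-allyloxycarbonylation, one Pd-catalysed decarboxylative asymmetric protonation sets C3 and frees the phenol in the last step. Both enantiomers converge, and the labile centre never meets base afterwards.
5. Enabling feature: C3 is the sole stereocentre and its H lies between the C4 ketone and the C6' aryl carbon, so it is acidic enough to be erased and rewritten. The OMe on C7', ortho to the C3–C6' bond, twists the aryl ring out of the enolate plane and makes the two enolate faces distinguishable.

Key step: step 7

With Meldrum's acid as proton donor the PHOX ligand enantiomer is chosen to give the (3S) ketone; the sense is checked on first use.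

**Route**

Step 1
Reactants: 1 4-bromo-3-methoxyphenol; 2 3-chloro-3-methylbut-1-yne
Product: 3 1-bromo-2-methoxy-4-[(2-methylbut-3-yn-2-yl)oxy]benzene
Conditions: K2CO3, KI, CuI (cat.), acetone, 56 °C
Reagents that add atoms: none
Why: Copper-catalysed propargylic etherification of the phenoxide (substitution through a copper acetylide/allenylidene-type ion pair) is the standard entry to aryl 1,1-dimethylpropargyl ethers and avoids SN2 attack at the tertiary chloride; no stereocentre is formed.

Step 2
Reactants: 3 1-bromo-2-methoxy-4-[(2-methylbut-3-yn-2-yl)oxy]benzene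
Product: 6 6-bromo-7-methoxy-2,2-dimethyl-2H-chromene, via allenylphenol 4 (not isolated), via o-quinone methide 5 (not isolated)
Conditions: PhNEt2, 190 °C
Reagents that add atoms: none
Why: Thermal aromatic propargyl Claisen rearrangement ([3,3] shift, enolisation to 4), [1,5]-H shift to 5 and oxa-6π-electrocyclisation close the pyran ring; the shift should go to the phenol carbon para to OMe (the other ortho carbon lies between two oxygen substituents), which places Br at C6 and OMe at C7.

Step 3
Reactants: 7 7-hydroxychroman-4-one
Product: 8 7-(methoxymethoxy)chroman-4-one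
Conditions: MOMCl, K2CO3, acetone, 0 °C to rt
Reagents that add atoms: chloromethyl methyl ether (MOMCl), COCCl
Why: Williamson-type O-alkylation of the acidic 7-OH (para to the ketone) gives an acetal that withstands NaOt-Bu and Pd(0) in step 4 and can be taken off while the material is still racemic.

Step 4
Reactants: 8 7-(methoxymethoxy)chroman-4-one; 6 6-bromo-7-methoxy-2,2-dimethyl-2H-chromene
Product: 9 rac-7-(methoxymethoxy)-3-(7-methoxy-2,2-dimethyl-2H-chromen-6-yl)chroman-4-one
Conditions: Pd2(dba)3 (2.5 mol%), XPhos (6 mol%), NaOt-Bu (2.2 equiv), toluene, 80 °C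
Reagents that add atoms: none
Why: Buchwald–Hartwig-type Pd-catalysed α-arylation of the ketone enolate, with a bulky biaryl phosphine to drive oxidative addition of the electron-rich ortho-substituted bromide and to favour monoarylation, forms the C3–C6' bond; C3 arises racemic on purpose, since step 7 rewrites it.

Step 5
Reactants: 9 rac-7-(methoxymethoxy)-3-(7-methoxy-2,2-dimethyl-2H-chromen-6-yl)chroman-4-one
Product: 10 rac-7-hydroxy-3-(7-methoxy-2,2-dimethyl-2H-chromen-6-yl)chroman-4-one
Conditions: conc. HCl (cat.), MeOH–THF 3:1, 40 °C
Reagents that add atoms: none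
Why: Acid-catalysed transacetalisation of the aryl MOM ether to methanol, under conditions of the kind used to unmask phenols next to 2,2-dimethyl-2H-chromenes; epimerisation at C3 is of no consequence at this stage.

Step 6
Reactants: 10 rac-7-hydroxy-3-(7-methoxy-2,2-dimethyl-2H-chromen-6-yl)chroman-4-one
Product: 12 allyl 7-[(allyloxycarbonyl)oxy]-3-(7-methoxy-2,2-dimethyl-2H-chromen-6-yl)-2H-chromen-4-yl carbonate, via dipotassium phenolate enolate 11 (not isolated)
Conditions: KHMDS (2.2 equiv), THF, −78 °C; then ClCO2CH2CH=CH2 (2.5 equiv), −78 to 0 °C
Reagents that add atoms: allyl chloroformate, C=CCOC(=O)Cl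
Why: Double deprotonation (7-OH, then C3–H between C4=O and the aryl ring) gives dianion 11, whose two oxygen centres are acylated by the hard chloroformate (enol carbonate formation as for Tsuji-type allylation substrates), so that C3 becomes sp2 and both enantiomers of 10 give one achiral compound.

Step 7
Reactants: 12 allyl 7-[(allyloxycarbonyl)oxy]-3-(7-methoxy-2,2-dimethyl-2H-chromen-6-yl)-2H-chromen-4-yl carbonate
Product: 14 (3S)-7-hydroxy-3-(7-methoxy-2,2-dimethyl-2H-chromen-6-yl)chroman-4-one (target CNP0226344.1), via allylpalladium enolate 13 (not isolated)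
Conditions: Pd2(dba)3 (5 mol%), (CF3)3-t-BuPHOX (12.5 mol%, the enantiomer that gives the (3S) ketone), Meldrum's acid (3 equiv), 1,4-dioxane, 40 °C
Reagents that add atoms: none
Why: Pd(0)–PHOX undergoes oxidative addition into both allyl carbonates and each carboxylate loses CO2, so the aryl carbonate gives the C7 phenoxide (protonated at once by Meldrum's acid) and the enol carbonate gives the chiral cationic (η3-allyl)Pd(PHOX) enolate 13 of the C3=C4–O unit; Meldrum's acid then transfers a proton to C3 and its anion takes up both allyl groups. The closest known reaction type is the Pd/PHOX-catalysed decarboxylative asymmetric protonation with Meldrum's acid of allyl β-keto esters (shown on 3-aryl-4-oxochroman-3-carboxylates with ortho-alkoxyaryl groups) and of allyl enol carbonates. No ring is closed in this step. The new stereocentre C3 is controlled by the catalyst alone: the proton is delivered to one face of the ligand-bound enolate, and the C7' methoxy group ortho to the C3–C6' bond holds the aryl ring twisted out of the enolate plane, which is the element that lets the ligand tell the two faces apart. The step needs C-protonation to outrun Tsuji-type C3-allylation and O-allylation of the phenoxide, which the excess of the acidic, soft carbon acid should secure, and it needs the product to keep its configuration, which the base-free medium and the position as last step should secure. Because 12 is achiral, both enantiomers of 10 are funnelled into (3S)-14.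

**Compound list**

1 | 4-bromo-3-methoxyphenol | COc1cc(O)ccc1Br | starting material
2 | 3-chloro-3-methylbut-1-yne | C#CC(C)(C)Cl | starting material
3 | 1-bromo-2-methoxy-4-[(2-methylbut-3-yn-2-yl)oxy]benzene | COc1cc(OC(C)(C)C#C)ccc1Br | intermediate
4 | 4-bromo-5-methoxy-2-(3-methylbuta-1,2-dien-1-yl)phenol (allenylphenol, not isolated) | COc1cc(O)c(C=C=C(C)C)cc1Br | intermediate
5 | (6Z)-4-bromo-3-methoxy-6-(3-methylbut-2-en-1-ylidene)cyclohexa-2,4-dien-1-one (o-quinone methide, not isolated) | O=C1C=C(OC)C(Br)=C/C1=C/C=C(C)C | intermediate
6 | 6-bromo-7-methoxy-2,2-dimethyl-2H-chromene | COc1cc2OC(C)(C)C=Cc2cc1Br | intermediate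
7 | 7-hydroxychroman-4-one | O=C1CCOc2cc(O)ccc12 | starting material
8 | 7-(methoxymethoxy)chroman-4-one | COCOc1ccc2C(=O)CCOc2c1 | intermediate
9 | rac-7-(methoxymethoxy)-3-(7-methoxy-2,2-dimethyl-2H-chromen-6-yl)chroman-4-one | COc1cc2c(cc1C1COc3cc(OCOC)ccc3C1=O)C=CC(C)(C)O2 | intermediate
10 | rac-7-hydroxy-3-(7-methoxy-2,2-dimethyl-2H-chromen-6-yl)chroman-4-one | COc1cc2c(cc1C1COc3cc(O)ccc3C1=O)C=CC(C)(C)O2 | intermediate
11 | dipotassium 3-(7-methoxy-2,2-dimethyl-2H-chromen-6-yl)-2H-chromene-4,7-diolate (phenolate enolate, not isolated) | COc1cc2c(cc1C1=C([O-])c3ccc([O-])cc3OC1)C=CC(C)(C)O2.[K+].[K+] | intermediate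
12 | allyl 7-[(allyloxycarbonyl)oxy]-3-(7-methoxy-2,2-dimethyl-2H-chromen-6-yl)-2H-chromen-4-yl carbonate | COc1cc2c(cc1C1=C(OC(=O)OCC=C)c3ccc(OC(=O)OCC=C)cc3OC1)C=CC(C)(C)O2 | intermediate
13 | allylpalladium(PHOX) 7-hydroxy-3-(7-methoxy-2,2-dimethyl-2H-chromen-6-yl)-2H-chromen-4-olate (not isolated; PHOX ligand omitted from the SMILES, allyl drawn σ-bound) | COc1cc2c(cc1C1=C([O-])c3ccc(O)cc3OC1)C=CC(C)(C)O2.C=CC[Pd+] | intermediate
14 | (3S)-7-hydroxy-3-(7-methoxy-2,2-dimethyl-2H-chromen-6-yl)chroman-4-one | COc1cc2c(cc1[C@H]1COc3cc(O)ccc3C1=O)C=CC(C)(C)O2 | target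

**Summary**

Total step count: 7
Longest linear sequence: 6 steps (steps 1, 2, 4, 5, 6, 7, from compound 1); the branch from compound 7 runs through 5 steps.

**Steps most likely to fail**

Step 7. The facial selectivity of the protonation may be too low. The Pd enolate may also be captured by the allyl fragment at C3 or at the phenoxide oxygen before it is protonated. Fallback: set out from 10 and use an asymmetric transfer hydrogenation with dynamic kinetic resolution. The racemic ketone is reduced with RuCl[(S,S)-TsDPEN](p-cymene) and HCO2H/Et3N in EtOAc at 40 °C, conditions under which C3 epimerises through the enol while only one enantiomer is reduced quickly. This should give cis-(3S,4S)-3-(7-methoxy-2,2-dimethyl-2H-chromen-6-yl)chromane-4,7-diol F1, the (4S) centre following the usual sense of this catalyst with aryl ketones and the cis relation following from hydride delivery anti to the aryl group. The temporary C4 carbinol is then oxidised back with activated MnO2 in CH2Cl2 at rt, a neutral oxidation of the para-hydroxybenzylic alcohol that does not touch C3, and the route is rejoined at 14.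

Step 4. The chromanone enolate may open by β-elimination of the ring phenoxide under hot alkoxide. Oxidative addition of the hindered, electron-rich bromide may be slow, and the more acidic product may be arylated a second time. Fallback: set out from 8 and 6 with inverted polarity, so that no enolate is involved. Ketone 8 is brominated at C3 (PhNMe3Br3, solid NaHCO3, THF, 0 °C) to rac-3-bromo-7-(methoxymethoxy)chroman-4-one F2. Bromide 6 is converted by magnesium insertion in the presence of LiCl and ZnCl2 (THF, rt) into (7-methoxy-2,2-dimethyl-2H-chromen-6-yl)zinc chloride F3. A nickel-catalysed Negishi arylation of the secondary α-bromo ketone (NiCl2·glyme, racemic pybox ligand, glyme/THF, −30 °C), which runs through the C3 radical under base-free conditions, then joins the two and returns to the route at 9.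

Step 2. The [3,3] shift may leak to the ortho carbon between the two oxygen substituents, and the material may decompose at the temperature needed. Fallback: set out from 1 and fix the regiochemistry by an electronically controlled acylation. Phenol 1 and 3-methylbut-2-enoic acid in Eaton's reagent (P2O5/MsOH, 70 °C) undergo Friedel–Crafts acylation ortho to OH and para to OMe, followed by oxa-Michael closure, to give 6-bromo-7-methoxy-2,2-dimethylchroman-4-one F4. Reduction with NaBH4 in MeOH gives rac-6-bromo-7-methoxy-2,2-dimethylchroman-4-ol F5. Acid-catalysed dehydration (p-TsOH, toluene, reflux) then returns to the route at 6.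

Further compounds
F1 | step 7 | (3S,4S)-3-(7-methoxy-2,2-dimethyl-2H-chromen-6-yl)chromane-4,7-diol | COc1cc2c(cc1[C@H]1COc3cc(O)ccc3[C@H]1O)C=CC(C)(C)O2
F2 | step 4 | rac-3-bromo-7-(methoxymethoxy)chroman-4-one | COCOc1ccc2C(=O)C(Br)COc2c1
F3 | step 4 | (7-methoxy-2,2-dimethyl-2H-chromen-6-yl)zinc chloride | COc1cc2OC(C)(C)C=Cc2cc1[Zn]Cl
F4 | step 2 | 6-bromo-7-methoxy-2,2-dimethylchroman-4-one | COc1cc2OC(C)(C)CC(=O)c2cc1Br
F5 | step 2 | rac-6-bromo-7-methoxy-2,2-dimethylchroman-4-ol | COc1cc2OC(C)(C)CC(O)c2cc1Br
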